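**Retrosynthetic overview**
1. Target ⇐ kinetic intramolecular aldol (C3–C4) that closes ring A on a 3,4-seco aldehyde lactone acid.
2. Ring B ⇐ Wolff ring contraction of a 6-diazo-7-ketone in a six-membered ring B′ (C8 shifts from C7 to C6, C7 becomes the carboxyl); this is the central step.
3. 19,10-Lactone ⇐ intramolecular Michael addition of a C10 propanoate to a C5=C6 enone; ring D and the C16 carbinol ⇐ carbonyl-ene closure of a C8 acetonyl group onto the ring C alkene.
4. Quaternary C8 ⇐ α′-alkylation; ring C ⇐ enantioselective desymmetrising Diels–Alder reaction of a p-quinol propanoate with butadiene.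
5. Quinol ester ⇐ p-benzoquinone + 3-(benzyloxy)propyl Grignard reagent + propanoyl chloride. Ring order: B′ → C → D → lactone → B (contraction) → A.

Convention (assumed): locants are gibberellane numbers of the target (C18 methyl, C19 lactone carbonyl, C7 carboxyl carbon on C6); α is the face of the lactone oxygen, H-5 and H-9 are β; ring B′ = C5, C6, C7, C8, C9, C10; benzyl groups are protecting groups; the target carries 16-OH endo (syn to C12) and 17-CH3 exo (syn to C14), as read from the SMILES.

**Step 1**
Reactants: 1 p-benzoquinone; 2 benzyl 3-bromopropyl ether; 3 propanoyl chloride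
Product: 6 1-[3-(benzyloxy)propyl]-4-oxocyclohexa-2,5-dien-1-yl propanoate, via Grignard reagent 4 (not isolated), via bromomagnesium quinolate 5 (not isolated)
Conditions: 2, Mg, THF, 25 °C; add to 1 in THF, −78 °C; then 3, −78 → 0 °C
Reagents that add atoms: none
Why: Grignard 1,2-addition to one quinone carbonyl gives the p-quinol alkoxide, which is O-acylated in the same flask by the acid chloride (esterification); the product is achiral and its ring carbons become C5–C10.

**Step 2**
Reactants: 6 1-[3-(benzyloxy)propyl]-4-oxocyclohexa-2,5-dien-1-yl propanoate; 7 buta-1,3-diene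
Product: 8 cis-fused Diels–Alder adduct (H-8β and H-9β; 10α-propanoyloxy; C12=C13)
Conditions: (S)-1-(2-methylphenyl)-3,3-diphenyltetrahydro-1H,3H-pyrrolo[1,2-c][1,3,2]oxazaborole + AlBr3 (10 mol% each), 7 (5 equiv), CH2Cl2, −40 °C
Reagents that add atoms: none
Why: Proposed new method: the cationic oxazaborolidine–AlBr3 Lewis acid binds the dienone carbonyl and butadiene adds suprafacially to C8=C9 on the face syn to the acyloxy group (the intrinsic facial bias of 4-acyloxy-4-alkyl dienones), while the aryl shield of the catalyst leaves only one of the two enantiotopic enone double bonds open on that face, so this desymmetrising Diels–Alder reaction forms ring C and fixes the cis ring fusion and the absolute configuration at C9 and C10 in one step; the closest known reactions are oxazaborolidinium-catalysed enantioselective Diels–Alder reactions of quinone monoketals and cyclic enones and the substrate-controlled syn-to-oxygen Diels–Alder reactions of p-quinol derivatives.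

**Step 3**
Reactants: 8 cis-fused Diels–Alder adduct; 9 3-bromo-2-methoxyprop-1-ene
Product: 11 8β-(2-oxopropyl) enone (quaternary C8), via enol ether 10 (not isolated)
Conditions: LiN(SiMe3)2 (1.05 equiv, inverse addition), THF–DMPU, −78 °C; 9, −78 → −40 °C; then 0.5 M oxalic acid (aq), THF, 0 °C
Reagents that add atoms: water, O
Why: The only acidic ketone proton is the α′-H at C8 (C6 is vinylic) and the ketone is far more acidic than the ester, so the cross-conjugated dienolate forms regiospecifically and is alkylated (enolate C-alkylation) on the convex β face, cis to H-9, before mild acid hydrolyses the enol ether to the methyl ketone that supplies C15, C16 and C17.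

**Step 4**
Reactants: 11 8β-(2-oxopropyl) enone
Product: 12 ring D tertiary alcohol (16-OH endo; C11=C12)
Conditions: Me2AlCl (3 equiv), CH2Cl2, −78 → 0 °C
Reagents that add atoms: none
Why: In this Lewis-acid-promoted intramolecular carbonyl-ene reaction the C16 ketone on the axial C8 side chain bonds to C13 while H-11 passes to oxygen through a six-membered transition state, which closes ring D, moves the alkene to C11=C12 and forces the oxygen onto the C11–C12 side of C16 (OH endo, methyl exo, as in the target).

**Step 5**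
Reactants: 12 ring D tertiary alcohol
Product: 13 19,10-lactone 7-ketone (H-5β; C6 methylene)
Conditions: KN(SiMe3)2 (2.2 equiv), THF, −78 → −20 °C; NH4Cl (aq)
Reagents that add atoms: none
Why: Intramolecular Michael addition (5-exo) of the propanoate enolate to C5 of the enone closes the γ-lactone, and because the short tether can reach C5 only from the α face the lactone is cis-fused and H-5 is β, while the C4 epimer ratio is irrelevant since C4 is re-enolised in step 10.

**Step 6**
Reactants: 13 19,10-lactone 7-ketone
Product: 15 6-diazo-7-ketone, via trifluoroacetyl ketone 14 (not isolated)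
Conditions: LiN(SiMe3)2 (2.1 equiv), THF, −78 °C; CF3CO2CH2CF3; then MeSO2N3, Et3N, H2O, MeCN, 25 °C
Reagents that add atoms: methanesulfonyl azide, CS(=O)(=O)N=[N+]=[N-]
Why: Detrifluoroacetylative diazo transfer (Regitz type) works because the ketone can enolise only towards C6 (C8 is quaternary), so the C6 trifluoroacetyl derivative forms and is exchanged for the diazo group without touching any stereocentre.

**Step 7**
Reactants: 15 6-diazo-7-ketone
Product: 18 6β benzyl ester of the ring-contracted acid, via ketene 16 (not isolated), via 6-epi benzyl ester 17 (not isolated)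
Conditions: hν (Hg lamp, Pyrex), BnOH, THF, 20 °C; then KOt-Bu (0.2 equiv), 0 °C
Reagents that add atoms: benzyl alcohol, OCc1ccccc1
Why: In the photochemical Wolff rearrangement loss of N2 is accompanied by a 1,2-shift of C8 from C7 to C6 (with retention at C8), which contracts ring B′ to the five-membered ring B and turns C7 into a ketene trapped by benzyl alcohol, and catalytic alkoxide then equilibrates the kinetically protonated C6 epimer to the more stable 6β ester (trans to C4).

**Step 8**
Reactants: 18 6β benzyl ester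
Product: 19 3,4-seco hydroxy acid
Conditions: H2 (1 atm), palladium on carbon (Pd/C, 10%), EtOAc–MeOH, 25 °C
Reagents that add atoms: none
Why: Heterogeneous catalytic hydrogenation saturates the unhindered C11=C12 bond and hydrogenolyses the benzyl ether and the benzyl ester in one operation without creating a stereocentre.

**Step 9**
Reactants: 19 3,4-seco hydroxy acid
Product: 20 3,4-seco aldehyde acid
Conditions: Dess–Martin periodinane (1.2 equiv), CH2Cl2, 0 → 25 °C
Reagents that add atoms: none
Why: Dess–Martin oxidation converts the primary alcohol into the C3 aldehyde and leaves the tertiary alcohol, the carboxylic acid and the lactone untouched.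

**Step 10**
Reactants: 20 3,4-seco aldehyde acid
Product: 21 CNP0343121.3 (3β,16-dihydroxy 19,10-lactone 7-acid)
Conditions: K2CO3 (2.5 equiv), MeOH, −20 → 0 °C, short contact; HCl (aq) to pH 3
Reagents that add atoms: none
Why: The intramolecular aldol reaction of the lactone enolate at C4 with the C3 aldehyde closes ring A; the tether can reach only one face of C4, which fixes the quaternary centre, and under non-chelating, kinetically controlled conditions the open transition state with the aldehyde oxygen anti to the lactone carbonyl is expected to give the axial 3β-alcohol as the major epimer.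

**Compound list**
1 | p-benzoquinone | O=C1C=CC(=O)C=C1 | starting material
2 | benzyl 3-bromopropyl ether (3-bromopropan-1-ol carried as its benzyl ether) | BrCCCOCc1ccccc1 | starting material
3 | propanoyl chloride | CCC(Cl)=O | starting material
4 | [3-(benzyloxy)propyl]magnesium bromide (Grignard reagent) | Br[Mg]CCCOCc1ccccc1 | intermediate
5 | bromomagnesium 1-[3-(benzyloxy)propyl]-4-oxocyclohexa-2,5-dien-1-olate (bromomagnesium quinolate) | O=C1C=CC(CCCOCc2ccccc2)(O[Mg]Br)C=C1 | intermediate
6 | 1-[3-(benzyloxy)propyl]-4-oxocyclohexa-2,5-dien-1-yl propanoate | CCC(=O)OC1(CCCOCc2ccccc2)C=CC(=O)C=C1 | intermediate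
7 | buta-1,3-diene | C=CC=C | starting material
8 | cis-fused adduct, 4-[3-(benzyloxy)propyl]-1-oxo-1,4,4a,5,8,8a-hexahydronaphthalen-4-yl propanoate; H-8 and H-9 β, propanoyloxy 10α, side chain 10β, alkenes C5=C6 and C12=C13 | CCC(=O)O[C@]3(CCCOCc4ccccc4)[C@@H]1CC=CC[C@@H]1C(=O)C=C3 | intermediate
9 | 3-bromo-2-methoxyprop-1-ene | C=C(OC)CBr | starting material
10 | enol ether: 8 with a 2-methoxyprop-2-en-1-yl group in place of H-8 (8β) | CCC(=O)O[C@]3(CCCOCc4ccccc4)[C@@H]1CC=CC[C@]1(CC(=C)OC)C(=O)C=C3 | intermediate
11 | 8β-(2-oxopropyl) enone: 8 with CH2C(=O)CH3 (C15, C16, C17) in place of H-8, cis to H-9 | CCC(=O)O[C@]3(CCCOCc4ccccc4)[C@@H]1CC=CC[C@]1(CC(C)=O)C(=O)C=C3 | intermediate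
12 | ring D tertiary alcohol: C16–C13 bond closed (bicyclo[3.2.1]oct-11-ene), 16-OH endo (syn to C12), 17-CH3 exo, 7-oxo-5-ene, 10α-propanoate | CCC(=O)O[C@]3(CCCOCc5ccccc5)[C@@H]1C=C[C@@H]4C[C@]1(C[C@]4(C)O)C(=O)C=C3 | intermediate
13 | 19,10-lactone 7-ketone: cis-fused γ-lactone C10–O–C19(=O)–C4H(CH3)–C5, H-5β, C6 methylene, C11=C12; C4 drawn as the epimer with methyl on the convex face | C[C@H]1C(=O)O[C@]3(CCCOCc5ccccc5)[C@@H]2C=C[C@@H]4C[C@]2(C[C@]4(C)O)C(=O)C[C@@H]31 | intermediate
14 | trifluoroacetyl ketone: 13 with COCF3 at C6 (C6 epimers, enolised) | C[C@H]1C(=O)O[C@]3(CCCOCc5ccccc5)[C@@H]2C=C[C@@H]4C[C@]2(C[C@]4(C)O)C(=O)C(C(=O)C(F)(F)F)[C@@H]31 | intermediate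
15 | 6-diazo-7-ketone | C[C@H]1C(=O)O[C@]3(CCCOCc5ccccc5)[C@@H]2C=C[C@@H]4C[C@]2(C[C@]4(C)O)C(=O)C(=[N+]=[N-])[C@@H]31 | intermediate
16 | ketene: ring B five-membered (C5, C6, C8, C9, C10), C6=C7=O | C[C@H]1C(=O)O[C@]3(CCCOCc5ccccc5)[C@@H]2C=C[C@@H]4C[C@]2(C[C@]4(C)O)C(=C=O)[C@@H]31 | intermediate
17 | 6-epi benzyl ester (7-ester α) | C[C@H]1C(=O)O[C@]3(CCCOCc5ccccc5)[C@@H]2C=C[C@@H]4C[C@]2(C[C@]4(C)O)[C@H](C(=O)OCc6ccccc6)[C@@H]31 | intermediate
18 | 6β benzyl ester: ring-contracted 19,10-lactone, benzyl 7-oate, 3-O-benzyl 3,4-seco chain, C11=C12, 16-OH | C[C@H]1C(=O)O[C@]3(CCCOCc5ccccc5)[C@@H]2C=C[C@@H]4C[C@]2(C[C@]4(C)O)[C@@H](C(=O)OCc6ccccc6)[C@@H]31 | intermediate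
19 | 3,4-seco hydroxy acid: 3-hydroxypropyl at C10, 7-oic acid, 19,10-lactone with C4–H, 16-OH | C[C@H]1C(=O)O[C@]3(CCCO)[C@@H]2CC[C@@H]4C[C@]2(C[C@]4(C)O)[C@@H](C(=O)O)[C@@H]31 | intermediate
20 | 3,4-seco aldehyde acid: 3-oxopropyl at C10 | C[C@H]1C(=O)O[C@]3(CCC=O)[C@@H]2CC[C@@H]4C[C@]2(C[C@]4(C)O)[C@@H](C(=O)O)[C@@H]31 | intermediate
21 | CNP0343121.3 (3β,16-dihydroxy 19,10-lactone 7-acid of the 20-norgibberellane series; 16-OH endo, 17-CH3 exo) | C[C@@]12C(=O)O[C@]3(CC[C@@H]1O)[C@@H]1CC[C@@H]4C[C@]1(C[C@]4(C)O)[C@@H](C(=O)O)[C@@H]32 | target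

**Totals and risk**
Total step count: 10. Longest linear sequence: 10 steps.

The three steps most likely to fail:

Step 2 (the new desymmetrising Diels–Alder reaction): the level or sense of enantioselection may be inadequate. Fallback, setting out from 6 and coming back at 8: run the cycloaddition with the achiral Lewis acid Et2AlCl (CH2Cl2, −20 °C), where the facial preference syn to the acyloxy group is substrate-controlled and known for quinol esters. This gives racemic adduct, that is 8 together with its mirror image, the ent-adduct F1. The two are separated by preparative chromatography on a chiral stationary phase, and 8 continues with step 3.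

Step 4 (carbonyl-ene closure of ring D): the ketone may be too weak an enophile, or may bond to C12 instead of C13. Fallback, setting out from 8 and coming back at 19: alkylate the lithium enolate of 8 (LiN(SiMe3)2, THF, −78 °C) with 2,3-dibromopropene to the vinyl bromide F2. Bu3SnH with AIBN (benzene, 80 °C) then closes ring D by 5-exo vinyl-radical cyclisation onto C13, giving the 16-methylene tricycle F3 with C11–C12 already saturated. OsO4 (cat.) with NaIO4 cleaves the exocyclic alkene to the 16-ketone F4. MeTi(OiPr)3 adds to this unhindered cyclopentanone from the exo face, in preference to the hindered conjugated 7-ketone, to give the tertiary alcohol F5 (OH endo, the 11,12-dihydro analogue of 12). F5 is taken through the conditions of steps 5, 6 and 7 as the lactone ketone F6, the diazo ketone F7 and the 6β benzyl ester F8, and hydrogenolysis of F8 under the conditions of step 8 gives 19.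

Step 10 (aldol closure of ring A): the 3α epimer may predominate, or retro-aldol equilibration may intervene. Fallback, setting out from 20 and coming back at 21: cyclise 20 under equilibrating conditions (NaOMe, MeOH, 25 °C), which gives 21 mixed with its 3α epimer F9. Oxidise the mixture with Dess–Martin periodinane to the single 3-ketone F10 and reduce it with K[(sec-Bu)3BH] in THF at −78 °C, where equatorial hydride delivery is expected to give the axial 3β-alcohol 21.

**Further compounds**
F1 | step 2 | ent-adduct (enantiomer of 8) | CCC(=O)O[C@@]3(CCCOCc4ccccc4)[C@H]1CC=CC[C@H]1C(=O)C=C3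
F2 | step 4 | vinyl bromide: 8 with a 2-bromoprop-2-en-1-yl group in place of H-8 (8β) | CCC(=O)O[C@]3(CCCOCc4ccccc4)[C@@H]1CC=CC[C@]1(CC(Br)=C)C(=O)C=C3
F3 | step 4 | 16-methylene tricycle (ring D closed, C11–C12 saturated, 7-oxo-5-ene, 10α-propanoate) | CCC(=O)O[C@]3(CCCOCc5ccccc5)[C@@H]1CC[C@@H]4C[C@]1(CC4=C)C(=O)C=C3
F4 | step 4 | 16-ketone (17-nor) | CCC(=O)O[C@]3(CCCOCc5ccccc5)[C@@H]1CC[C@@H]4C[C@]1(CC4=O)C(=O)C=C3
F5 | step 4 | tertiary alcohol, 11,12-dihydro analogue of 12 (16-OH endo) | CCC(=O)O[C@]3(CCCOCc5ccccc5)[C@@H]1CC[C@@H]4C[C@]1(C[C@]4(C)O)C(=O)C=C3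
F6 | step 4 | lactone ketone, 11,12-dihydro analogue of 13 | C[C@H]1C(=O)O[C@]3(CCCOCc5ccccc5)[C@@H]2CC[C@@H]4C[C@]2(C[C@]4(C)O)C(=O)C[C@@H]31
F7 | step 4 | diazo ketone, 11,12-dihydro analogue of 15 | C[C@H]1C(=O)O[C@]3(CCCOCc5ccccc5)[C@@H]2CC[C@@H]4C[C@]2(C[C@]4(C)O)C(=O)C(=[N+]=[N-])[C@@H]31
F8 | step 4 | 6β benzyl ester, 11,12-dihydro analogue of 18 | C[C@H]1C(=O)O[C@]3(CCCOCc5ccccc5)[C@@H]2CC[C@@H]4C[C@]2(C[C@]4(C)O)[C@@H](C(=O)OCc6ccccc6)[C@@H]31
F9 | step 10 | 3α epimer of 21 | C[C@@]12C(=O)O[C@]3(CC[C@H]1O)[C@@H]1CC[C@@H]4C[C@]1(C[C@]4(C)O)[C@@H](C(=O)O)[C@@H]32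
F10 | step 10 | 3-ketone (3-oxo analogue of 21) | C[C@@]12C(=O)O[C@]3(CCC1=O)[C@@H]1CC[C@@H]4C[C@]1(C[C@]4(C)O)[C@@H](C(=O)O)[C@@H]32
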